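**Plan**
- Retrosynthesis cuts both lactone O–C(aryl) bonds first (O1–C8a of each dihydrocoumarin half), then both cyclobutane–aryl bonds (C4–C4a), then the pyran O–CMe2 bond of the aryl donor.
- Enabling feature: the cyclobutane (C3, C4, C3', C4') is all-cis and the molecule has only a C2 axis. With both O1–C8a bonds open it is a meso 2,4-diaryl-1,3-diacid in which each carboxyl sits between two enantiotopic aryl groups, so the chirality lies only in which carboxyl pairs with which aryl.
- Forward: the 2,2-dimethyl-2H-pyran ring is closed on a bromo-iodo-salicylaldehyde; two such arenes are put on cis-cyclobutane-1,3-dicarboxylic acid bis(quinolin-8-yl amide) by double C–H arylation; the auxiliaries are removed; both lactone rings are closed last, in one operation.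
- Stereochemistry: relative (all-cis) from the amide-directed, retentive C–H arylation; absolute from catalyst-controlled desymmetrisation in the double lactonisation. Arene regiochemistry comes from the bromine placed at chromene C5.

Key step: step 6

Assumption: the sense of induction of the chiral diamine–copper catalyst in step 6 cannot be predicted; the ligand enantiomer that leads to 14 would be assigned by the first experiment.

**Step 1**
Reactants: 1 2-bromo-6-hydroxybenzaldehyde
Product: 2 2-bromo-6-hydroxy-3-iodobenzaldehyde
Conditions: NIS (1.05 equiv), TsOH·H2O (10 mol %), MeCN, 0 °C to rt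
Reagents that add atoms: N-iodosuccinimide, O=C1CCC(=O)N1I
Why: Electrophilic aromatic iodination; the phenolic OH directs para (the position that is also ortho to bromine, as in the iodination of 3-halophenols to 3-halo-4-iodophenols) and the hydrogen-bonded formyl group should hold the reaction at mono-iodination; no stereocentre.

**Step 2**
Reactants: 2 2-bromo-6-hydroxy-3-iodobenzaldehyde; 3 2-methylprop-1-enylmagnesium bromide
Product: 5 5-bromo-6-iodo-2,2-dimethyl-2H-chromene, via allylic alcohol 4 (not isolated)
Conditions: 3 (2.5 equiv), THF, −40 to 0 °C; aq NH4Cl; crude 4, PPTS (10 mol %), toluene, 80 °C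
Reagents that add atoms: none
Why: Grignard 1,2-addition to the aldehyde (one equivalent is spent on the phenol), then acid-promoted loss of water from the ortho-hydroxybenzylic allylic alcohol 4 to an ortho-quinone methide that closes by oxa-6π electrocyclisation to the 2,2-dimethyl-2H-pyran; the ring-fusion position is fixed by the aldehyde carbon and the carbinol stereocentre of 4 is lost.

**Step 3**
Reactants: 6 cis-cyclobutane-1,3-dicarboxylic acid; 7 quinolin-8-amine
Product: 8 cis-N1,N3-di(quinolin-8-yl)cyclobutane-1,3-dicarboxamide
Conditions: 7 (2.2 equiv), EDC·HCl (2.5 equiv), DMAP (0.3 equiv), CH2Cl2, 0 °C to rt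
Reagents that add atoms: none
Why: Carbodiimide amide coupling puts the bidentate 8-aminoquinoline auxiliary on both carboxyl groups; the cis-1,3 arrangement (the more stable isomer) is kept.

**Step 4**
Reactants: 8 cis-N1,N3-di(quinolin-8-yl)cyclobutane-1,3-dicarboxamide; 5 5-bromo-6-iodo-2,2-dimethyl-2H-chromene (3 equiv)
Product: 10 all-cis (meso) 2,4-bis(5-bromo-2,2-dimethyl-2H-chromen-6-yl)-N1,N3-di(quinolin-8-yl)cyclobutane-1,3-dicarboxamide, via mono-aryl bis-amide 9 (not isolated)
Conditions: Pd(OAc)2 (20 mol %), AgOAc (4 equiv), (BnO)2PO2H (40 mol %), t-AmOH, 110 °C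
Reagents that add atoms: none
Why: Auxiliary-directed C(sp3)–H arylation in a divalent/tetravalent palladium cycle: N,N-chelation holds palladium on the amide face, concerted metalation–deprotonation of the methylene C–H cis to the carbonyl gives a five-membered palladacycle, the C–I bond (not C–Br) adds oxidatively and C–C reductive elimination occurs with retention, so each aryl enters cis to both amides and the second methylene follows via 9 to the all-cis meso cyclobutane, as is known for double arylation of cyclobutane carboxamides.

**Step 5**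
Reactants: 10 all-cis (meso) 2,4-bis(5-bromo-2,2-dimethyl-2H-chromen-6-yl)-N1,N3-di(quinolin-8-yl)cyclobutane-1,3-dicarboxamide
Product: 12 all-cis (meso) 2,4-bis(5-bromo-2,2-dimethyl-2H-chromen-6-yl)cyclobutane-1,3-dicarboxylic acid, via bis(N-Boc) imide 11 (not isolated)
Conditions: Boc2O (6 equiv), DMAP (0.4 equiv), MeCN, 60 °C; evaporate; LiOH·H2O (5 equiv), 30% H2O2 (12 equiv), THF/H2O 3:1, 0 °C; Na2SO3; 1 M HCl to pH 3
Reagents that add atoms: hydrogen peroxide, OO (carboxyl OH oxygens of 12); di-tert-butyl dicarbonate, CC(C)(C)OC(=O)OC(=O)OC(C)(C)C (Boc groups of 11 only)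
Why: N-Boc activation makes the amide an imide, so that lithium hydroperoxide attacks the exocyclic acyl carbon and expels the Boc-aminoquinoline (the usual two-stage cleavage of N-aryl auxiliaries); the weakly basic nucleophile at 0 °C should leave the all-cis centres, the aryl bromides and the chromene alkenes untouched.

**Step 6**
Reactants: 12 all-cis (meso) 2,4-bis(5-bromo-2,2-dimethyl-2H-chromen-6-yl)cyclobutane-1,3-dicarboxylic acid
Product: 14 syn head-to-tail cyclobutane dimer of seselin (target; 3S,4R,3'S,4'R in coumarin numbering), via monolactone bromo acid 13 (not isolated)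
Conditions: CuI (20 mol %), C2-symmetric N,N'-dimethyl-1,2-diphenylethane-1,2-diamine (40 mol %; the antipode that furnishes 14), Cs2CO3 (2.5 equiv), 1,4-dioxane (0.02 M), 90 °C; AcOH quench
Reagents that add atoms: none
Why: Proposed new method: Cs2CO3 gives the dicarboxylate, one carboxylate binds the diamine-ligated CuI (monovalent copper), the C–Br bond of one of the two cis-vicinal, enantiotopic aryl groups adds oxidatively within the chelate (trivalent copper, seven-membered metallacycle) and C–O reductive elimination closes the six-membered lactone by intramolecular O-arylation at the ipso carbon (a 6-exo-type closure onto the arene carbon), after which the same sequence on the other side of 13 closes the second lactone. The closest known reaction types are the copper/chiral-diamine desymmetrising intramolecular Ullmann C–N and C–O couplings, in which one nucleophile selects between two enantiotopic 2-haloaryl groups, and the racemic copper-mediated lactonisation of 2-halobiaryl carboxylic acids; new here is the carboxylate as the selecting nucleophile. No stereocentre is made: the four all-cis ring carbons come from step 4, and the absolute configuration is decided only by which of its two neighbouring aryl bromides the first carboxylate captures, under control of the chiral diamine on copper. The second closure needs no selection, because the remaining carboxylate can reach only the one remaining bromide (each arene carries a single bromine and one arene cannot bridge both carboxyls), so neither a meso nor a mismatched bis-lactone can form and the enantiomeric purity of 13 passes to 14. The selectivity to be secured is therefore enantiotopic-group selection in the first C–O coupling plus ipso regiochemistry on the arene; the substrate supplies the latter through the bromine at chromene C5 (a position flanked on both sides that a C–H lactonisation would avoid) and supports the former through the rigid all-cis cyclobutane that holds both aryl bromides within reach of the bound carboxylate. Carboxylate α-carbons do not epimerise under carbonate, and the cis-fused lactones, once formed, cannot epimerise without becoming trans-fused.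

**Compound list**
1 | 2-bromo-6-hydroxybenzaldehyde | O=Cc1c(O)cccc1Br | starting material
2 | 2-bromo-6-hydroxy-3-iodobenzaldehyde | O=Cc1c(O)ccc(I)c1Br | intermediate
3 | 2-methylprop-1-enylmagnesium bromide | CC(C)=C[Mg]Br | starting material
4 | 3-bromo-2-(1-hydroxy-3-methylbut-2-en-1-yl)-4-iodophenol (racemic allylic alcohol) | CC(C)=CC(O)c1c(O)ccc(I)c1Br | intermediate (not isolated)
5 | 5-bromo-6-iodo-2,2-dimethyl-2H-chromene | CC1(C)C=Cc2c(Br)c(I)ccc2O1 | intermediate
6 | cis-cyclobutane-1,3-dicarboxylic acid | OC(=O)[C@H]1C[C@@H](C(=O)O)C1 | starting material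
7 | quinolin-8-amine (8-aminoquinoline) | Nc1cccc2cccnc12 | starting material
8 | cis-N1,N3-di(quinolin-8-yl)cyclobutane-1,3-dicarboxamide | O=C(Nc1cccc2cccnc12)[C@H]1C[C@@H](C(=O)Nc2cccc3cccnc23)C1 | intermediate
9 | all-cis 2-(5-bromo-2,2-dimethyl-2H-chromen-6-yl)-N1,N3-di(quinolin-8-yl)cyclobutane-1,3-dicarboxamide (achiral) | O=C(Nc1cccc2cccnc12)[C@H]1[C@@H](c2ccc3OC(C)(C)C=Cc3c2Br)[C@@H](C(=O)Nc2cccc3cccnc23)C1 | intermediate (not isolated)
10 | all-cis (meso) 2,4-bis(5-bromo-2,2-dimethyl-2H-chromen-6-yl)-N1,N3-di(quinolin-8-yl)cyclobutane-1,3-dicarboxamide | O=C(Nc1cccc2cccnc12)[C@H]1[C@@H](c2ccc3OC(C)(C)C=Cc3c2Br)[C@@H](C(=O)Nc2cccc3cccnc23)[C@H]1c1ccc2OC(C)(C)C=Cc2c1Br | intermediate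
11 | N1,N3-bis(tert-butoxycarbonyl) derivative of 10 (all-cis, meso) | CC(C)(C)OC(=O)N(c1cccc2cccnc12)C(=O)[C@H]1[C@@H](c2ccc3OC(C)(C)C=Cc3c2Br)[C@@H](C(=O)N(C(=O)OC(C)(C)C)c2cccc3cccnc23)[C@H]1c1ccc2OC(C)(C)C=Cc2c1Br | intermediate (not isolated)
12 | all-cis (meso) 2,4-bis(5-bromo-2,2-dimethyl-2H-chromen-6-yl)cyclobutane-1,3-dicarboxylic acid | OC(=O)[C@H]1[C@@H](c2ccc3OC(C)(C)C=Cc3c2Br)[C@@H](C(=O)O)[C@H]1c1ccc2OC(C)(C)C=Cc2c1Br | intermediate
13 | monolactone bromo acid: all-cis cyclobuta-fused 3,4-dihydroseselin with CO2H on the cyclobutane carbon next to the benzylic carbon and the 5-bromo-2,2-dimethyl-2H-chromen-6-yl group on the carbon next to the lactone α-carbon; absolute sense as in 14 | CC1(C)C=Cc2c(ccc3c2OC(=O)[C@H]2[C@@H]3[C@@H](C(=O)O)[C@H]2c2ccc3OC(C)(C)C=Cc3c2Br)O1 | intermediate (not isolated)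
14 | syn head-to-tail cyclobutane dimer of seselin (8,8-dimethyl-2H,8H-pyrano[2,3-f]chromen-2-one), all four cyclobutane hydrogens cis, lactone α-carbons S and benzylic carbons R | CC1(C)C=Cc2c(ccc3c2OC(=O)[C@H]2[C@@H]3[C@H]3C(=O)Oc4c5c(ccc4[C@H]32)OC(C)(C)C=C5)O1 | target

**Count and risks**
Total steps: 6. Longest linear sequence: 5 (steps 1, 2, 4, 5, 6).

1. Step 6. What may go wrong: poor discrimination of the two enantiotopic aryl bromides by the chiral copper carboxylate, or slow C–O reductive elimination from the weakly nucleophilic carboxylate with competing protodebromination. Fallback (known chemistry), setting out from 12: stoichiometric copper thiophene-2-carboxylate, Cu(O2CC4H3S) (monovalent copper), in NMP at 120 °C, the known racemic Ullmann-type lactonisation of ortho-halo aryl carboxylic acids, should close both lactones without a chiral ligand and give the racemate, that is 14 together with the enantiomer of 14 F1. Preparative chromatography on a chiral stationary phase (cellulose tris(3,5-dimethylphenylcarbamate)) then comes back to the route at 14.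

2. Step 4. What may go wrong: slow oxidative addition of the ortho-bromo aryl iodide to the palladacycle, so that the reaction stops at 9 or the iodide is lost to homocoupling. Fallback, setting out from 8: the bromine is left out of the aryl donor and put in after the C–C bonds exist.
   - Kabbe condensation of 1-(2-hydroxy-5-iodophenyl)ethanone with acetone (pyrrolidine) gives 6-iodo-2,2-dimethylchroman-4-one F2, an unhindered iodide.
   - Under the conditions of step 4 this should give the all-cis bis(2,2-dimethyl-4-oxochroman-6-yl) bis-amide F3.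
   - The two-stage cleavage of step 5 gives the all-cis diketo diacid F4.
   - Ketone-directed ortho C–H bromination ([(C5Me5)RhCl2]2, trivalent rhodium, AgSbF6, N-bromosuccinimide, pivalic acid, 1,2-dichloroethane, 60 °C) can reach only C5 of each chromanone and gives the dibromo diketo diacid F5.
   - NaBH4 in MeOH gives the bis(chroman-4-ol) diacid F6, and TsOH in toluene at 80 °C dehydrates it to the chromene diacid, which is 12, where the route is rejoined.

3. Step 5. What may go wrong: attack of hydroperoxide at the carbamate carbonyl instead of the hindered acyl carbon (returning 10), or base-induced epimerisation of the strained all-cis centres. Fallback, setting out from 10: methanolysis of the 8-aminoquinoline amides catalysed by nickel bis(2,2,6,6-tetramethylheptane-3,5-dionate), Ni(C11H19O2)2 (divalent nickel), in MeOH at 100 °C under neutral conditions gives the all-cis dimethyl ester F7. Me3SnOH in 1,2-dichloroethane at 80 °C, a non-basic ester cleavage that does not enolise the α-carbons, then comes back to the route at 12.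

**Further compounds**
F1 | step 6 | enantiomer of 14 | CC1(C)C=Cc2c(ccc3c2OC(=O)[C@@H]2[C@H]3[C@@H]3C(=O)Oc4c5c(ccc4[C@@H]32)OC(C)(C)C=C5)O1
F2 | step 4 | 6-iodo-2,2-dimethylchroman-4-one | CC1(C)CC(=O)c2cc(I)ccc2O1
F3 | step 4 | all-cis (meso) 2,4-bis(2,2-dimethyl-4-oxochroman-6-yl)-N1,N3-di(quinolin-8-yl)cyclobutane-1,3-dicarboxamide | O=C(Nc1cccc2cccnc12)[C@H]1[C@@H](c2ccc3OC(C)(C)CC(=O)c3c2)[C@@H](C(=O)Nc2cccc3cccnc23)[C@H]1c1ccc2OC(C)(C)CC(=O)c2c1
F4 | step 4 | all-cis (meso) 2,4-bis(2,2-dimethyl-4-oxochroman-6-yl)cyclobutane-1,3-dicarboxylic acid | OC(=O)[C@H]1[C@@H](c2ccc3OC(C)(C)CC(=O)c3c2)[C@@H](C(=O)O)[C@H]1c1ccc2OC(C)(C)CC(=O)c2c1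
F5 | step 4 | all-cis (meso) 2,4-bis(5-bromo-2,2-dimethyl-4-oxochroman-6-yl)cyclobutane-1,3-dicarboxylic acid | OC(=O)[C@H]1[C@@H](c2ccc3OC(C)(C)CC(=O)c3c2Br)[C@@H](C(=O)O)[C@H]1c1ccc2OC(C)(C)CC(=O)c2c1Br
F6 | step 4 | all-cis 2,4-bis(5-bromo-4-hydroxy-2,2-dimethylchroman-6-yl)cyclobutane-1,3-dicarboxylic acid (carbinol centres unassigned) | OC(=O)[C@H]1[C@@H](c2ccc3OC(C)(C)CC(O)c3c2Br)[C@@H](C(=O)O)[C@H]1c1ccc2OC(C)(C)CC(O)c2c1Br
F7 | step 5 | dimethyl all-cis (meso) 2,4-bis(5-bromo-2,2-dimethyl-2H-chromen-6-yl)cyclobutane-1,3-dicarboxylate | COC(=O)[C@H]1[C@@H](c2ccc3OC(C)(C)C=Cc3c2Br)[C@@H](C(=O)OC)[C@H]1c1ccc2OC(C)(C)C=Cc2c1Br
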